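**Retrosynthetic overview**
1. Target 16 ⇐ C6–geranyl bond, made last by C-alkylation of triol ketone 14 with geranyl bromide 15, so the geranyl alkenes never meet an oxidant, an organolithium or H2.
2. 14 ⇐ C8–benzoyl bond: 8-bromide 9 (C8-selective NBS bromination of tribenzyl ether 8), Br/Li exchange and Weinreb amide 10; all three benzyl ethers removed by hydrogenolysis.
3. Chromanol 7 ⇐ o-prenylphenol 5 by the new step: phenol-directed Hf/bis-hydroxamic-acid asymmetric epoxidation with in-flask 6-endo epoxide opening, which closes the pyran ring and sets C3 (R).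
4. 5 ⇐ 3,5-bis(benzyloxy)phenol 1 + carbonate 2: Pd O-tert-prenylation, then aromatic Claisen onto one of two equivalent ortho carbons.
5. Ring order: the arene is bought; the dihydropyran ring (step 3) is the only ring built.

Assumption: step 3 is written for the ligand enantiomer that delivers (3R)-7, but the facial sense of this new reaction is not predictable, so the configuration of 7 is checked (Mosher esters, or comparison with 7 from the fallback); 1, 2, 10 and 15 are taken as commercial.

**Step 1**
Reactants: 1 3,5-bis(benzyloxy)phenol; 2 tert-butyl (2-methylbut-3-en-2-yl) carbonate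
Product: 3 1,3-bis(benzyloxy)-5-[(2-methylbut-3-en-2-yl)oxy]benzene
Conditions: Pd(PPh3)4 (2 mol%), 4 Å MS, THF, 0 °C → rt
Reagents that add atoms: none
Why: Tsuji–Trost O-allylation in which ionisation of 2 gives a 1,1-dimethyl-π-allyl-Pd complex plus tert-butoxide (which deprotonates 1), and the phenoxide attacks the more substituted allyl terminus under kinetic control to give the tertiary ether; no stereocentre is formed.

**Step 2**
Reactants: 3 1,3-bis(benzyloxy)-5-[(2-methylbut-3-en-2-yl)oxy]benzene
Product: 5 3,5-bis(benzyloxy)-2-(3-methylbut-2-en-1-yl)phenol, via Claisen dienone 4 (not isolated)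
Conditions: PhNEt2, 130 °C, 3 h
Reagents that add atoms: none
Why: Aromatic Claisen rearrangement, whose [3,3] shift delivers the allyl terminus to either of the two equivalent ortho carbons and turns the 1,1-dimethylallyl ether into a linear prenyl group, after which dienone 4 re-aromatises by tautomerisation (the basic solvent suppresses acid-induced ether cleavage and premature chroman formation).

**Step 3**
Reactants: 5 3,5-bis(benzyloxy)-2-(3-methylbut-2-en-1-yl)phenol
Product: 7 (3R)-5,7-bis(benzyloxy)-2,2-dimethyl-3,4-dihydro-2H-chromen-3-ol, via epoxyphenol 6 (not isolated)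
Conditions: Hf(OtBu)4 (10 mol%), N,N'-(trans-cyclohexane-1,2-diyl)bis(N-hydroxy-2,2-diphenylacetamide) (11 mol%, the enantiomer that gives (R)-epoxide 6), DMPU (20 mol%), cumene hydroperoxide (1.5 equiv), 4 Å MS, toluene, 0 °C; then CSA (10 mol%), CH2Cl2, 0 °C
Reagents that add atoms: cumene hydroperoxide, CC(C)(OO)c1ccccc1
Why: Proposed new method: phenol-directed Hf(IV)/chiral bis-hydroxamic-acid epoxidation terminated by 6-endo epoxide opening, in which the phenoxide of 5 exchanges onto the Hf(ligand)(cumylperoxide) centre and the bound peroxide oxygen is delivered intramolecularly to the prenyl double bond held three atoms away (a rigid bishomoallylic relationship), so the C2-symmetric ligand pocket selects one olefin face to give (R)-epoxide 6, and the Lewis acid (completed by catalytic CSA) then opens the epoxide at its tertiary carbon with the same phenol oxygen, closing the pyran 6-endo without ever breaking the secondary C–O bond, so the epoxide configuration becomes C3 (R) of 7; the closest known reaction types are the Zr/Hf–bis-hydroxamic-acid directed asymmetric epoxidation of homoallylic and bishomoallylic alcohols and the racemic vanadium-catalysed phenol-directed epoxidation–cyclisation of 2-allylphenols, neither of which has been shown enantioselectively with a phenol as the directing group.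

**Step 4**
Reactants: 7 (3R)-5,7-bis(benzyloxy)-2,2-dimethyl-3,4-dihydro-2H-chromen-3-ol
Product: 8 (3R)-3,5,7-tris(benzyloxy)-2,2-dimethyl-3,4-dihydro-2H-chromene
Conditions: NaH, BnBr, Bu4NI (cat.), DMF, 0 °C → rt
Reagents that add atoms: benzyl bromide, BrCc1ccccc1
Why: Williamson etherification masks the 3-OH for the organolithium step as a benzyl ether that later leaves together with the two aryl benzyl ethers, and it reacts at oxygen only so C3 keeps its (R) configuration.

**Step 5**
Reactants: 8 (3R)-3,5,7-tris(benzyloxy)-2,2-dimethyl-3,4-dihydro-2H-chromene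
Product: 9 (3R)-3,5,7-tris(benzyloxy)-8-bromo-2,2-dimethyl-3,4-dihydro-2H-chromene
Conditions: NBS (1.0 equiv), CH2Cl2, −78 → 0 °C, dark
Reagents that add atoms: N-bromosuccinimide, O=C1CCC(=O)N1Br
Why: Electrophilic aromatic bromination goes to C8, which is flanked by the tied-back ring oxygen and is less hindered than C6 between two benzyloxy groups (the selectivity pattern of 5,7-di-O-benzyl flavan-3-ols), and the regiochemistry is confirmed by NOE from the remaining aryl H to both ArOCH2 groups.

**Step 6**
Reactants: 9 (3R)-3,5,7-tris(benzyloxy)-8-bromo-2,2-dimethyl-3,4-dihydro-2H-chromene; 10 N-methoxy-N-methylbenzamide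
Product: 13 [(3R)-3,5,7-tris(benzyloxy)-2,2-dimethyl-3,4-dihydro-2H-chromen-8-yl](phenyl)methanone, via aryllithium 11 (not isolated), via lithium hemiaminal alkoxide 12 (not isolated)
Conditions: n-BuLi (1.05 equiv), THF, −78 °C, 10 min; then 10, −78 → 0 °C; then H2O
Reagents that add atoms: none
Why: Bromine–lithium exchange followed by Weinreb ketone synthesis, in which the chelated tetrahedral adduct 12 prevents over-addition and collapses to the ketone on work-up, while the benzyl ethers and the C3 stereocentre are inert at −78 °C.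

**Step 7**
Reactants: 13 [(3R)-3,5,7-tris(benzyloxy)-2,2-dimethyl-3,4-dihydro-2H-chromen-8-yl](phenyl)methanone
Product: 14 [(3R)-3,5,7-trihydroxy-2,2-dimethyl-3,4-dihydro-2H-chromen-8-yl](phenyl)methanone
Conditions: H2 (1 atm), 20% Pd(OH)2/C, EtOAc–MeOH 4:1, rt, stopped at 3 equiv uptake
Reagents that add atoms: none
Why: Catalytic hydrogenolysis cleaves the three O–CH2Ph bonds (never C3–O) while the di-ortho-substituted, electron-rich benzophenone carbonyl, hydrogen-bonded to 7-OH once freed, resists reduction.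

**Step 8**
Reactants: 14 [(3R)-3,5,7-trihydroxy-2,2-dimethyl-3,4-dihydro-2H-chromen-8-yl](phenyl)methanone; 15 geranyl bromide, (2E)-1-bromo-3,7-dimethylocta-2,6-diene
Product: 16 [(3R)-6-[(2E)-3,7-dimethylocta-2,6-dien-1-yl]-3,5,7-trihydroxy-2,2-dimethyl-3,4-dihydro-2H-chromen-8-yl](phenyl)methanone
Conditions: KOH (2.2 equiv), H2O, 0 °C; 15 (1.1 equiv), 0 °C → rt
Reagents that add atoms: none
Why: C-alkylation of an acylphloroglucinol-type phenoxide in water, where hydrogen-bond solvation of oxygen favours attack through the only free ring carbon (C6), and SN2 displacement on the primary allylic bromide keeps the E geometry while the un-ionised 3-OH and C3 are untouched.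

**Compound list**
1 | 3,5-bis(benzyloxy)phenol | Oc1cc(OCc2ccccc2)cc(OCc2ccccc2)c1 | starting material
2 | tert-butyl (2-methylbut-3-en-2-yl) carbonate | C=CC(C)(C)OC(=O)OC(C)(C)C | starting material
3 | 1,3-bis(benzyloxy)-5-[(2-methylbut-3-en-2-yl)oxy]benzene | C=CC(C)(C)Oc1cc(OCc2ccccc2)cc(OCc2ccccc2)c1 | intermediate
4 | 3,5-bis(benzyloxy)-6-(3-methylbut-2-en-1-yl)cyclohexa-2,4-dien-1-one (racemic, transient) | CC(C)=CCC1C(=O)C=C(OCc2ccccc2)C=C1OCc1ccccc1 | intermediate
5 | 3,5-bis(benzyloxy)-2-(3-methylbut-2-en-1-yl)phenol | CC(C)=CCc1c(O)cc(OCc2ccccc2)cc1OCc1ccccc1 | intermediate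
6 | 3,5-bis(benzyloxy)-2-{[(2R)-3,3-dimethyloxiran-2-yl]methyl}phenol | CC1(C)O[C@@H]1Cc1c(O)cc(OCc2ccccc2)cc1OCc1ccccc1 | intermediate
7 | (3R)-5,7-bis(benzyloxy)-2,2-dimethyl-3,4-dihydro-2H-chromen-3-ol | c1c(OCc2ccccc2)cc(OCc2ccccc2)c2c1OC(C)(C)[C@H](O)C2 | intermediate
8 | (3R)-3,5,7-tris(benzyloxy)-2,2-dimethyl-3,4-dihydro-2H-chromene | c1c(OCc2ccccc2)cc(OCc2ccccc2)c2c1OC(C)(C)[C@H](OCc1ccccc1)C2 | intermediate
9 | (3R)-3,5,7-tris(benzyloxy)-8-bromo-2,2-dimethyl-3,4-dihydro-2H-chromene | Brc1c(OCc2ccccc2)cc(OCc2ccccc2)c2c1OC(C)(C)[C@H](OCc1ccccc1)C2 | intermediate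
10 | N-methoxy-N-methylbenzamide | CON(C)C(=O)c1ccccc1 | starting material
11 | [(3R)-3,5,7-tris(benzyloxy)-2,2-dimethyl-3,4-dihydro-2H-chromen-8-yl]lithium | [Li]c1c(OCc2ccccc2)cc(OCc2ccccc2)c2c1OC(C)(C)[C@H](OCc1ccccc1)C2 | intermediate
12 | lithium [(3R)-3,5,7-tris(benzyloxy)-2,2-dimethyl-3,4-dihydro-2H-chromen-8-yl][methoxy(methyl)amino](phenyl)methanolate (epimers at the new carbon) | CON(C)C(O[Li])(c1ccccc1)c1c(OCc2ccccc2)cc(OCc2ccccc2)c2c1OC(C)(C)[C@H](OCc1ccccc1)C2 | intermediate
13 | [(3R)-3,5,7-tris(benzyloxy)-2,2-dimethyl-3,4-dihydro-2H-chromen-8-yl](phenyl)methanone | O=C(c1ccccc1)c1c(OCc2ccccc2)cc(OCc2ccccc2)c2c1OC(C)(C)[C@H](OCc1ccccc1)C2 | intermediate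
14 | [(3R)-3,5,7-trihydroxy-2,2-dimethyl-3,4-dihydro-2H-chromen-8-yl](phenyl)methanone | O=C(c1ccccc1)c1c(O)cc(O)c2c1OC(C)(C)[C@H](O)C2 | intermediate
15 | geranyl bromide, (2E)-1-bromo-3,7-dimethylocta-2,6-diene | CC(C)=CCC/C(C)=C/CBr | starting material
16 | [(3R)-6-[(2E)-3,7-dimethylocta-2,6-dien-1-yl]-3,5,7-trihydroxy-2,2-dimethyl-3,4-dihydro-2H-chromen-8-yl](phenyl)methanone (CNP0186586.1) | CC(C)=CCC/C(C)=C/Cc1c(O)c2c(c(C(=O)c3ccccc3)c1O)OC(C)(C)[C@H](O)C2 | target

**Totals**
Total step count: 8. Longest linear sequence: 8 steps (1 → 16).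

**Three steps most likely to fail**

Step 3 (the proposed new method). The phenoxide may bind Hf without useful face control, or the epoxide may open 5-exo to the dihydrobenzofuran carbinol. The fallback uses known chemistry, sets out from 5 and comes back at 7. DDQ (1.1 equiv, benzene, 60 °C) cyclodehydrogenates the o-prenylphenol to 5,7-bis(benzyloxy)-2,2-dimethyl-2H-chromene F1, so the ring is closed before oxidation and no 5-exo/6-endo question remains. Jacobsen–Katsuki epoxidation of F1 ((R,R)-(salen)Mn(III)Cl 4 mol%, 4-phenylpyridine N-oxide, buffered NaOCl, CH2Cl2, 0 °C) gives (3R,4R)-5,7-bis(benzyloxy)-3,4-epoxy-2,2-dimethyl-3,4-dihydro-2H-chromene F2; the catalyst antipode is chosen by analogy with 2,2-dimethylchromene. F2 is acid-labile and is used crude after filtration through basic alumina. LiAlH4 (THF, −20 °C) delivers hydride to benzylic C4 and leaves the C3–O bond intact, giving 7.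

Step 6 (acylation of a di-ortho-oxygenated aryllithium). Addition to the Weinreb amide may be slow enough for 11 to be quenched or to attack a benzylic OCH2. The fallback sets out from 9 and comes back at 13. Aryllithium 11 is generated as before and trapped with the more electrophilic benzaldehyde (−78 °C) to give [(3R)-3,5,7-tris(benzyloxy)-2,2-dimethyl-3,4-dihydro-2H-chromen-8-yl](phenyl)methanol F3 as an inconsequential epimer mixture at the carbinol carbon. Dess–Martin periodinane (NaHCO3, CH2Cl2, rt) oxidises F3 to 13.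

Step 8 (C- versus O-geranylation). O-alkylation at the acidic 5-OH, ipso-alkylation at C4a or double alkylation can lower the yield. The fallback sets out from 14 and comes back at 16. Geranyl bromide 15 with K2CO3 in acetone (rt) alkylates only the non-chelated 5-OH to give [(3R)-5-{[(2E)-3,7-dimethylocta-2,6-dien-1-yl]oxy}-3,7-dihydroxy-2,2-dimethyl-3,4-dihydro-2H-chromen-8-yl](phenyl)methanone F4. Montmorillonite K10 (CH2Cl2, 0 °C) then induces the [1,3] O→C shift of the geranyl group to the only free neighbouring ring carbon, C6, giving 16.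

**Further compounds**
F1 | step 3 | 5,7-bis(benzyloxy)-2,2-dimethyl-2H-chromene | c1c(OCc2ccccc2)cc(OCc2ccccc2)c2c1OC(C)(C)C=C2
F2 | step 3 | (3R,4R)-5,7-bis(benzyloxy)-3,4-epoxy-2,2-dimethyl-3,4-dihydro-2H-chromene | c1c(OCc2ccccc2)cc(OCc2ccccc2)c2c1OC(C)(C)[C@@H]3O[C@H]23
F3 | step 6 | [(3R)-3,5,7-tris(benzyloxy)-2,2-dimethyl-3,4-dihydro-2H-chromen-8-yl](phenyl)methanol | OC(c1ccccc1)c1c(OCc2ccccc2)cc(OCc2ccccc2)c2c1OC(C)(C)[C@H](OCc1ccccc1)C2
F4 | step 8 | [(3R)-5-{[(2E)-3,7-dimethylocta-2,6-dien-1-yl]oxy}-3,7-dihydroxy-2,2-dimethyl-3,4-dihydro-2H-chromen-8-yl](phenyl)methanone | O=C(c1ccccc1)c1c(O)cc(OC/C=C(\C)CCC=C(C)C)c2c1OC(C)(C)[C@H](O)C2
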